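**Plan**

- Retrosynthesis: the protecting groups and one extra ring C=C (C3=C4) go last. The oxepine (O1, C2 quaternary, C3, C4, C5=C6, C7) is then cut at C3–C4 and O1–C7. This gives an O1–C2–C3 piece carrying the aryl ketone and the carboxyl, and a C4–C7 piece carrying the terpenoid side chain.
- Enabling feature: C2 bears no hydrogen, so O1–C2–C3 can be carried as a tertiary α-hydroxy aldehyde that cannot enolise or epimerise. C4–C5=C6–C7 is a but-2-ene-1,4-diyl unit, carried as a 1,3-dienylphosphonium salt with phosphorus on C4.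
- Key event: the C2 alkoxide adds to C7 of the dienylphosphonium salt and the ylide formed at C4 olefinates the aldehyde C3. The extra C3=C4 bond is then saturated with diimide.
- Forward order: aldol of the protected acetophenone with an α-keto ester, then ozonolysis to the aldehyde. Separately, myrcene is taken through allylic oxidation, 1,4-chloroacetoxylation and quaternisation. The annulation closes the only new ring (the arene is bought), followed by reduction and global deprotection.
- Stereochemistry: C2 is set in the amine-catalysed aldol and not touched afterwards. The side-chain (E)-alkene comes from the SeO2 oxidation of myrcene, and the ring alkene position from the annulation.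

Key step: step 9

Assumption: the quinidine-derived amine in step 3 is assumed to deliver the (S)-adduct; if it delivers the antipode, the quinine-derived pseudo-enantiomer is used instead.

**Route**

Step 1
Reactants: 1 2′,5′-dihydroxyacetophenone
Product: 2 1-[2,5-bis(methoxymethoxy)phenyl]ethan-1-one
Conditions: MOMCl, NaH, DMF, 0 → 20 °C
Reagents that add atoms: chloromethyl methyl ether, COCCl
Why: Williamson-type O-alkylation of both phenoxides; NaH is used so that the hydrogen-bonded 2′-OH also reacts.

Step 2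
Reactants: 3 (E)-2-oxo-4-phenylbut-3-enoic acid
Product: 4 methoxymethyl (E)-2-oxo-4-phenylbut-3-enoate
Conditions: MOMCl, iPr2NEt, CH2Cl2, 0 °C
Reagents that add atoms: chloromethyl methyl ether, COCCl
Why: O-alkylation of the carboxylate gives an ester that is removed later by the same mild acid as the aryl ethers, so no basic hydrolysis is needed at the end.

Step 3
Reactants: 2 1-[2,5-bis(methoxymethoxy)phenyl]ethan-1-one; 4 methoxymethyl (E)-2-oxo-4-phenylbut-3-enoate
Product: 5 methoxymethyl (2S,3E)-2-{2-[2,5-bis(methoxymethoxy)phenyl]-2-oxoethyl}-2-hydroxy-4-phenylbut-3-enoate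
Conditions: 9-amino-9-deoxy-epi-quinidine (20 mol %), 4-nitrobenzoic acid (40 mol %), dioxane, 25 °C
Reagents that add atoms: none
Why: Amine-catalysed direct aldol addition (enamine catalysis): the enamine of 2 should add 1,2 to the ketone carbonyl of 4, which is held by hydrogen bonding to the protonated quinuclidine, so the catalyst sets the new stereocentre at C2.

Step 4
Reactants: 5 methoxymethyl (2S,3E)-2-{2-[2,5-bis(methoxymethoxy)phenyl]-2-oxoethyl}-2-hydroxy-4-phenylbut-3-enoate
Product: 6 methoxymethyl (2S)-4-[2,5-bis(methoxymethoxy)phenyl]-2-formyl-2-hydroxy-4-oxobutanoate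
Conditions: O3, CH2Cl2, −78 °C; then PPh3, −78 → 0 °C; used crude at once
Reagents that add atoms: ozone, O=[O+][O-]
Why: Ozonolysis (Criegee mechanism) should cleave the styryl C=C bond, the only alkene in 5, faster than the acyl-deactivated arene; the aldehyde formed has no α-hydrogen and C2 is untouched.

Step 5
Reactants: 7 myrcene (7-methyl-3-methylideneocta-1,6-diene)
Product: 8 (2E)-2-methyl-6-methylideneocta-2,7-dien-1-ol
Conditions: SeO2 (cat.), t-BuOOH, salicylic acid (cat.), CH2Cl2, 20 °C
Reagents that add atoms: tert-butyl hydroperoxide, CC(C)(C)OO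
Why: Riley allylic oxidation (ene reaction, then [2,3]-sigmatropic shift) should hydroxylate the (E)-methyl group of the most electron-rich, trisubstituted alkene; the cyclic transition states give the (E)-allylic alcohol.

Step 6
Reactants: 8 (2E)-2-methyl-6-methylideneocta-2,7-dien-1-ol
Product: 9 tert-butyl(dimethyl){[(2E)-2-methyl-6-methylideneocta-2,7-dien-1-yl]oxy}silane
Conditions: TBSCl, imidazole, DMF, 20 °C
Reagents that add atoms: tert-butyldimethylsilyl chloride, CC(C)(C)[Si](C)(C)Cl
Why: Silylation of the primary alcohol; the free hydroxyl would otherwise compete as the oxygen nucleophile in step 9.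

Step 7
Reactants: 9 tert-butyl(dimethyl){[(2E)-2-methyl-6-methylideneocta-2,7-dien-1-yl]oxy}silane
Product: 10 (2E,5E)-7-{[tert-butyl(dimethyl)silyl]oxy}-2-(2-chloroethylidene)-6-methylhept-5-en-1-yl acetate
Conditions: Pd(OAc)2 (5 mol %), p-benzoquinone (20 mol %), MnO2, LiCl, LiOAc, acetone–AcOH 4:1, 25 °C
Reagents that add atoms: lithium chloride, [Li+].[Cl-]; acetic acid, CC(=O)O
Why: Palladium-catalysed oxidative 1,4-chloroacetoxylation of a conjugated diene: divalent palladium binds only the diene, acetate attacks the methylene terminus next to the branched carbon and chloride goes to the far unsubstituted terminus of the π-allyl complex, so acetate ends on the future C7 and chloride on the future C4.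

Step 8
Reactants: 10 (2E,5E)-7-{[tert-butyl(dimethyl)silyl]oxy}-2-(2-chloroethylidene)-6-methylhept-5-en-1-yl acetate
Product: 11 {(2E)-4-acetoxy-3-[(3E)-5-{[tert-butyl(dimethyl)silyl]oxy}-4-methylpent-3-en-1-yl]but-2-en-1-yl}triphenylphosphonium chloride
Conditions: PPh3, MeCN, 60 °C
Reagents that add atoms: triphenylphosphine, c1ccc(cc1)P(c1ccccc1)c1ccccc1
Why: SN2 quaternisation of the primary allylic chloride places phosphorus on the future C4; the allylic acetate is inert without a catalyst.

Step 9
Reactants: 6 methoxymethyl (2S)-4-[2,5-bis(methoxymethoxy)phenyl]-2-formyl-2-hydroxy-4-oxobutanoate; 11 {(2E)-4-acetoxy-3-[(3E)-5-{[tert-butyl(dimethyl)silyl]oxy}-4-methylpent-3-en-1-yl]but-2-en-1-yl}triphenylphosphonium chloride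
Product: 14 methoxymethyl (2S)-2-{2-[2,5-bis(methoxymethoxy)phenyl]-2-oxoethyl}-6-[(3E)-5-{[tert-butyl(dimethyl)silyl]oxy}-4-methylpent-3-en-1-yl]-2,7-dihydrooxepine-2-carboxylate, via dienylphosphonium chloride 12 (not isolated), via allylic phosphonium ylide 13 (not isolated)
Conditions: 11, NaH (1.05 equiv), THF–DMF 4:1, 0 °C (gives 12); added slowly to 6 + NaH (1.0 equiv), THF, −20 → 25 °C, 0.01 M
Reagents that add atoms: none
Why: Proposed new method: base removes acetic acid from 11 (vinylogous E1cB) to give the 1,3-dienylphosphonium cation 12; the sodium alkoxide of 6 should add to its unsubstituted terminal carbon (oxa-1,6-addition, O1–C7), giving allylic ylide 13, whose phosphorus-bearing carbon C4 olefinates the neighbouring aldehyde C3 with loss of Ph3PO (intramolecular Wittig reaction). The closest known reaction types are the vinylphosphonium oxa-Michael/Wittig annulation of hydroxy carbonyl compounds to 2,5-dihydrofurans and 2H-chromenes, and the butadienylphosphonium annulation of ketone enolates to cyclohexa-1,3-dienes. The one ring is closed by attack of ylide carbon C4 on the exocyclic C=O carbon C3 (7-exo-trig) followed by oxaphosphetane collapse; no stereocentre is formed, and C2 cannot epimerise because it carries no hydrogen. The step needs δ- over β-addition and ring closure over oligomerisation: the δ-CH2 is terminal and unhindered while the β-CH is shielded by the PPh3 group and would give a non-stabilised ylide, allylic phosphonium ylides olefinate only at the α-carbon so no five-membered ether can arise from 13, and high dilution favours the intramolecular step. Only the ylide with C4 and C7 cis across C5=C6 can cyclise, and reversible oxa-addition should funnel material through it.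

Step 10
Reactants: 14 methoxymethyl (2S)-2-{2-[2,5-bis(methoxymethoxy)phenyl]-2-oxoethyl}-6-[(3E)-5-{[tert-butyl(dimethyl)silyl]oxy}-4-methylpent-3-en-1-yl]-2,7-dihydrooxepine-2-carboxylate
Product: 15 methoxymethyl (2R)-2-{2-[2,5-bis(methoxymethoxy)phenyl]-2-oxoethyl}-6-[(3E)-5-{[tert-butyl(dimethyl)silyl]oxy}-4-methylpent-3-en-1-yl]-2,3,4,7-tetrahydrooxepine-2-carboxylate
Conditions: 2-nitrobenzenesulfonylhydrazide (in portions), Et3N, CH2Cl2, 25 °C
Reagents that add atoms: none
Why: Diimide reduction (concerted syn transfer of two hydrogens) should take the cis-disubstituted C3=C4 bond much faster than the two trisubstituted alkenes, without 1,4-addition or alkene migration; the descriptor at C2 changes from S to R only because the ranking of its substituents changes.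

Step 11
Reactants: 15 methoxymethyl (2R)-2-{2-[2,5-bis(methoxymethoxy)phenyl]-2-oxoethyl}-6-[(3E)-5-{[tert-butyl(dimethyl)silyl]oxy}-4-methylpent-3-en-1-yl]-2,3,4,7-tetrahydrooxepine-2-carboxylate
Product: 16 (2R)-2-[2-(2,5-dihydroxyphenyl)-2-oxoethyl]-6-[(3E)-5-hydroxy-4-methylpent-3-en-1-yl]-2,3,4,7-tetrahydrooxepine-2-carboxylic acid
Conditions: TFA–CH2Cl2–H2O 2:8:1, 0 → 20 °C
Reagents that add atoms: none
Why: Acid-catalysed acetal hydrolysis should remove the three methoxymethyl groups (two aryl ethers, one ester) and the silyl ether together; the ring ether oxygen is deactivated by the adjacent carboxyl group, so the oxepine and C2 should survive.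

**Compound list**

1 | 2′,5′-dihydroxyacetophenone | CC(=O)c1cc(O)ccc1O | starting material
2 | 1-[2,5-bis(methoxymethoxy)phenyl]ethan-1-one | CC(=O)c1cc(OCOC)ccc1OCOC | intermediate
3 | (E)-2-oxo-4-phenylbut-3-enoic acid | O=C(O)C(=O)/C=C/c1ccccc1 | starting material
4 | methoxymethyl (E)-2-oxo-4-phenylbut-3-enoate | COCOC(=O)C(=O)/C=C/c1ccccc1 | intermediate
5 | methoxymethyl (2S,3E)-2-{2-[2,5-bis(methoxymethoxy)phenyl]-2-oxoethyl}-2-hydroxy-4-phenylbut-3-enoate | c1ccccc1/C=C/[C@@](CC(=O)c1cc(OCOC)ccc1OCOC)(C(=O)OCOC)O | intermediate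
6 | methoxymethyl (2S)-4-[2,5-bis(methoxymethoxy)phenyl]-2-formyl-2-hydroxy-4-oxobutanoate | O=C[C@@](CC(=O)c1cc(OCOC)ccc1OCOC)(C(=O)OCOC)O | intermediate
7 | myrcene (7-methyl-3-methylideneocta-1,6-diene) | CC(C)=CCCC(=C)C=C | starting material
8 | (2E)-2-methyl-6-methylideneocta-2,7-dien-1-ol | C/C(=C\CCC(=C)C=C)CO | intermediate
9 | tert-butyl(dimethyl){[(2E)-2-methyl-6-methylideneocta-2,7-dien-1-yl]oxy}silane | C/C(=C\CCC(=C)C=C)CO[Si](C)(C)C(C)(C)C | intermediate
10 | (2E,5E)-7-{[tert-butyl(dimethyl)silyl]oxy}-2-(2-chloroethylidene)-6-methylhept-5-en-1-yl acetate | ClC/C=C(/COC(C)=O)CC/C=C(\C)CO[Si](C)(C)C(C)(C)C | intermediate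
11 | {(2E)-4-acetoxy-3-[(3E)-5-{[tert-butyl(dimethyl)silyl]oxy}-4-methylpent-3-en-1-yl]but-2-en-1-yl}triphenylphosphonium chloride | [Cl-].CC(=O)OC/C(CC/C=C(\C)CO[Si](C)(C)C(C)(C)C)=C/C[P+](c1ccccc1)(c1ccccc1)c1ccccc1 | intermediate
12 | {(1E)-3-[(3E)-5-{[tert-butyl(dimethyl)silyl]oxy}-4-methylpent-3-en-1-yl]buta-1,3-dien-1-yl}triphenylphosphonium chloride | [Cl-].C=C(CC/C=C(\C)CO[Si](C)(C)C(C)(C)C)/C=C/[P+](c1ccccc1)(c1ccccc1)c1ccccc1 | intermediate
13 | methoxymethyl (2S)-4-[2,5-bis(methoxymethoxy)phenyl]-2-formyl-4-oxo-2-({(2Z)-2-[(3E)-5-{[tert-butyl(dimethyl)silyl]oxy}-4-methylpent-3-en-1-yl]-4-(triphenyl-λ5-phosphanylidene)but-2-en-1-yl}oxy)butanoate | O=C[C@@](CC(=O)c1cc(OCOC)ccc1OCOC)(C(=O)OCOC)OC/C(CC/C=C(\C)CO[Si](C)(C)C(C)(C)C)=C\C=P(c1ccccc1)(c1ccccc1)c1ccccc1 | intermediate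
14 | methoxymethyl (2S)-2-{2-[2,5-bis(methoxymethoxy)phenyl]-2-oxoethyl}-6-[(3E)-5-{[tert-butyl(dimethyl)silyl]oxy}-4-methylpent-3-en-1-yl]-2,7-dihydrooxepine-2-carboxylate | C1=C[C@@](CC(=O)c2cc(OCOC)ccc2OCOC)(C(=O)OCOC)OCC(CC/C=C(\C)CO[Si](C)(C)C(C)(C)C)=C1 | intermediate
15 | methoxymethyl (2R)-2-{2-[2,5-bis(methoxymethoxy)phenyl]-2-oxoethyl}-6-[(3E)-5-{[tert-butyl(dimethyl)silyl]oxy}-4-methylpent-3-en-1-yl]-2,3,4,7-tetrahydrooxepine-2-carboxylate | C1C[C@@](CC(=O)c2cc(OCOC)ccc2OCOC)(C(=O)OCOC)OCC(CC/C=C(\C)CO[Si](C)(C)C(C)(C)C)=C1 | intermediate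
16 | (2R)-2-[2-(2,5-dihydroxyphenyl)-2-oxoethyl]-6-[(3E)-5-hydroxy-4-methylpent-3-en-1-yl]-2,3,4,7-tetrahydrooxepine-2-carboxylic acid | C/C(=C\CCC1=CCC[C@@](CC(=O)c2cc(O)ccc2O)(C(=O)O)OC1)CO | target

**Step count and risks**

Total steps: 11. Longest linear sequence: 7 (steps 5 to 11, from myrcene).

Steps most likely to fail:

1. Step 9 (Proposed new method). The oxa-addition of the hindered tertiary alkoxide may be too slow. Addition at the β-carbon, intermolecular olefination, or base-induced retro-aldol or α-ketol rearrangement of the alkoxide may win instead. The fallback closes the ring by olefin metathesis; it sets out from 2 and 10 and comes back at 15, so step 10 is not needed either. 2-Oxohex-5-enoic acid is esterified as in step 2 to methoxymethyl 2-oxohex-5-enoate F1. The aldol addition of step 3 is run with 2 and F1, using the quinidine- or quinine-derived amine (pseudo-enantiomer chosen for the configuration of F2), to give the hex-5-enoate tertiary alcohol F2. In parallel, 10 is reduced with LiAlH4 (hydride displacement of the allylic chloride, cleavage of the acetate) to the 2-ethylidene allylic alcohol F3, which CBr4/PPh3 converts into the allylic bromide F4. Williamson etherification of F2 with F4 (NaH, Bu4NI, THF, 0 °C) gives the diene ether F5. Ring-closing metathesis with the second-generation Grubbs catalyst (terminal alkene onto the ethylidene alkene, propene lost) forms the C5=C6 bond and gives 15.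

2. Step 3. Enamine formation from the ortho-substituted ketone may be slow, facial selectivity may be poor, or conjugate addition may compete with 1,2-addition. The fallback sets out from 2 and 4 and comes back at 5. The lithium enolate of 2 (LDA, THF, −78 °C) is added to 4 under kinetic control to give the racemic aldol adduct F6. Compound 5 is then separated from its enantiomer by preparative chromatography on a chiral stationary phase.

3. Step 7. The diene may be consumed by Diels–Alder reaction with the quinone, the two allyl termini may not be fully differentiated, or the silyl ether may be lost in the acidic medium. The fallback sets out from 9 and comes back at 12. Pt(PPh3)4-catalysed 1,4-diboration of 9 with bis(pinacolato)diboron gives the bis(boronate) F7 with the two boryl-methyl groups cis. NaOH/H2O2 oxidation gives the (Z)-diol F8. MsCl, LiCl and 2,4,6-collidine in DMF give the (Z)-dichloride F9. PPh3 (1 equiv, MeCN) quaternises the less hindered CH2Cl remote from the branch to give the chloro phosphonium chloride F10. NaH then removes HCl from F10 to give 12.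

Further compounds
F1 | step 9 | methoxymethyl 2-oxohex-5-enoate | C=CCCC(=O)C(=O)OCOC
F2 | step 9 | methoxymethyl (2R)-2-{2-[2,5-bis(methoxymethoxy)phenyl]-2-oxoethyl}-2-hydroxyhex-5-enoate | C=CCC[C@@](CC(=O)c1cc(OCOC)ccc1OCOC)(C(=O)OCOC)O
F3 | step 9 | (2E,5E)-7-{[tert-butyl(dimethyl)silyl]oxy}-2-ethylidene-6-methylhept-5-en-1-ol | C/C=C(/CO)CC/C=C(\C)CO[Si](C)(C)C(C)(C)C
F4 | step 9 | tert-butyl{[(2E,6E)-6-(bromomethyl)-2-methylocta-2,6-dien-1-yl]oxy}dimethylsilane | C/C=C(/CBr)CC/C=C(\C)CO[Si](C)(C)C(C)(C)C
F5 | step 9 | methoxymethyl (2R)-2-{2-[2,5-bis(methoxymethoxy)phenyl]-2-oxoethyl}-2-{[(2E,5E)-7-{[tert-butyl(dimethyl)silyl]oxy}-2-ethylidene-6-methylhept-5-en-1-yl]oxy}hex-5-enoate | C=CCC[C@@](CC(=O)c1cc(OCOC)ccc1OCOC)(C(=O)OCOC)OC/C(CC/C=C(\C)CO[Si](C)(C)C(C)(C)C)=C/C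
F6 | step 3 | racemic methoxymethyl (3E)-2-{2-[2,5-bis(methoxymethoxy)phenyl]-2-oxoethyl}-2-hydroxy-4-phenylbut-3-enoate | COCOC(=O)C(O)(CC(=O)c1cc(OCOC)ccc1OCOC)/C=C/c1ccccc1
F7 | step 7 | 2,2′-{(2E)-2-[(3E)-5-{[tert-butyl(dimethyl)silyl]oxy}-4-methylpent-3-en-1-yl]but-2-ene-1,4-diyl}bis(4,4,5,5-tetramethyl-1,3,2-dioxaborolane), boryl-methyl groups cis | CC1(C)C(C)(C)OB(O1)C/C=C(\CB1OC(C)(C)C(C)(C)O1)CC/C=C(\C)CO[Si](C)(C)C(C)(C)C
F8 | step 7 | (2Z)-2-[(3E)-5-{[tert-butyl(dimethyl)silyl]oxy}-4-methylpent-3-en-1-yl]but-2-ene-1,4-diol | OC/C=C(\CO)CC/C=C(\C)CO[Si](C)(C)C(C)(C)C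
F9 | step 7 | tert-butyl{[(2E,6Z)-8-chloro-6-(chloromethyl)-2-methylocta-2,6-dien-1-yl]oxy}dimethylsilane | ClC/C=C(\CCl)CC/C=C(\C)CO[Si](C)(C)C(C)(C)C
F10 | step 7 | {(2Z)-4-chloro-3-[(3E)-5-{[tert-butyl(dimethyl)silyl]oxy}-4-methylpent-3-en-1-yl]but-2-en-1-yl}triphenylphosphonium chloride | [Cl-].ClC/C(CC/C=C(\C)CO[Si](C)(C)C(C)(C)C)=C\C[P+](c1ccccc1)(c1ccccc1)c1ccccc1
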